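**Retrosynthetic overview**

1. The route rests on ring A of the benzofuran (C3a, C4, C5, C6, C7, C7a). It carries OH on C4, the chiral 2-hydroxy-3-methylbut-3-enyl chain on C5, OMe on C6 and H on C7, which is the pattern formed when a ketene carbon becomes a phenol carbon beside the two carbons of a 1-methoxyalkyne. Ring A is therefore built last, onto a finished 2-aryl-3-carboxyfuran (ring B, already bearing aryl ring C).
2. Key disconnection: C7–C7a, C4–C5, C6–C7 and C3a–C4 are cut together, leading back to 2-furyl diazoketone 8 and (R)-methoxyalkyne 15 (Wolff rearrangement, [2+2] addition, four-electron opening, six-electron closure).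
3. Diazoketone 8: Suzuki coupling at C5 of 4,5-dibromofuran-2-carboxylic acid, methoxycarbonylation of the remaining C4–Br, phenol silylation, then acid chloride and diazomethane. The free acid and the methyl ester are distinct from the first step.
4. Alkyne 15: methacrolein to isopropenyloxirane, hydrolytic kinetic resolution (sets the only stereocentre), Lewis-acid-free opening at CH2 by sodium methoxyacetylide, silylation.
5. End game: the C3 ester is reduced to CH2OH and oxidised to CHO, then fluoride removes both silyl ethers.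

Key step: step 9

Remark: 1, 2, 9 and 12 are taken as catalogue chemicals. The kinetic resolution of 10 is assumed to follow the sense known for terminal alkyl and vinyl epoxides, the (S,S)-catalyst leaving the (S)-epoxide; the configuration would be confirmed on 14 through its Mosher esters.

**Route**

Step 1
Reactants: 1 4,5-dibromofuran-2-carboxylic acid; 2 3-methoxy-4-(4,4,5,5-tetramethyl-1,3,2-dioxaborolan-2-yl)phenol
Product: 3 4-bromo-5-(4-hydroxy-2-methoxyphenyl)furan-2-carboxylic acid
Conditions: Pd(PPh3)4 (5 mol%), Na2CO3 (3.5 equiv), 1,4-dioxane/H2O 4:1, 85 °C; then aq. HCl to pH 3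
Reagents that add atoms: none
Why: Suzuki–Miyaura coupling in which zerovalent palladium inserts much faster into the C5–Br bond next to the ring oxygen than into the β C4–Br bond (the usual site selectivity of 2,3-dibromofurans), so that only C5 should be arylated while the carboxylate and phenolate are tolerated.

Step 2
Reactants: 3 4-bromo-5-(4-hydroxy-2-methoxyphenyl)furan-2-carboxylic acid
Product: 4 5-(4-hydroxy-2-methoxyphenyl)-4-(methoxycarbonyl)furan-2-carboxylic acid
Conditions: Pd(OAc)2 (5 mol%), Xantphos (6 mol%), CO (1 atm), Et3N (4 equiv), MeOH/DMF 1:1, 75 °C; then aq. HCl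
Reagents that add atoms: carbon monoxide [C-]#[O+]; methanol CO
Why: Palladium-catalysed methoxycarbonylation of a heteroaryl bromide, in which the acylpalladium intermediate is trapped by methanol while the C2 carboxylic acid (present as its ammonium salt) is not esterified, so the two carboxyl groups come out differentiated.

Step 3
Reactants: 4 5-(4-hydroxy-2-methoxyphenyl)-4-(methoxycarbonyl)furan-2-carboxylic acid
Product: 6 5-[4-(tert-butyldimethylsilyloxy)-2-methoxyphenyl]-4-(methoxycarbonyl)furan-2-carboxylic acid, via silyl ester 5 (not isolated)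
Conditions: TBSCl (2.5 equiv), imidazole (5 equiv), DMF, rt; then THF/H2O/AcOH, rt
Reagents that add atoms: tert-butyldimethylsilyl chloride CC(C)(C)[Si](C)(C)Cl
Why: Standard silylation with TBSCl and imidazole caps both the phenol and the acid, and the far more labile silyl ester should hydrolyse selectively under the mild aqueous acidic work-up, leaving the aryl silyl ether.

Step 4
Reactants: 6 5-[4-(tert-butyldimethylsilyloxy)-2-methoxyphenyl]-4-(methoxycarbonyl)furan-2-carboxylic acid
Product: 8 methyl 5-(diazoacetyl)-2-[4-(tert-butyldimethylsilyloxy)-2-methoxyphenyl]furan-3-carboxylate, via acid chloride 7 (not isolated)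
Conditions: (COCl)2 (1.5 equiv), DMF (cat.), CH2Cl2, 0 °C to rt, evaporate; then CH2N2 (3 equiv), Et2O/THF, 0 °C
Reagents that add atoms: diazomethane C=[N+]=[N-]
Why: Acid chloride formation followed by C-acylation of diazomethane (the first stage of the Arndt–Eistert sequence), with a second equivalent of diazomethane scavenging HCl so that the α-diazoketone is not converted into a chloromethyl ketone.

Step 5
Reactants: 9 methacrolein
Product: 10 racemic 2-(prop-1-en-2-yl)oxirane
Conditions: Me3S+ I− (1.1 equiv), NaH (1.1 equiv), DMSO, 0 °C to rt; product distilled from the mixture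
Reagents that add atoms: trimethylsulfonium iodide C[S+](C)C.[I-]
Why: Corey–Chaykovsky epoxidation, in which the sulfonium ylide adds 1,2 to the enal carbonyl and the betaine closes to the racemic vinyl epoxide, which is separated from DMSO by distillation.

Step 6
Reactants: 10 racemic 2-(prop-1-en-2-yl)oxirane
Product: 11 (S)-2-(prop-1-en-2-yl)oxirane
Conditions: (S,S)-N,N'-bis(3,5-di-tert-butylsalicylidene)-1,2-cyclohexanediaminocobalt acetate (trivalent cobalt, 0.5 mol%), H2O (0.55 equiv), neat, 0 °C to rt; distil
Reagents that add atoms: none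
Why: Jacobsen hydrolytic kinetic resolution of a terminal epoxide, in which the (S,S)-catalyst hydrolyses the (R)-enantiomer at its CH2 terminus so that the unreacted (S)-epoxide is distilled away from the non-volatile diol, and this fixes the only stereocentre of the target.

Step 7
Reactants: 11 (S)-2-(prop-1-en-2-yl)oxirane; 12 chloroacetaldehyde dimethyl acetal
Product: 14 (R)-6-methoxy-2-methylhex-1-en-5-yn-3-ol, via sodium methoxyacetylide 13 (not isolated)
Conditions: 12 (1.5 equiv), NaNH2 (4.5 equiv), liq. NH3, −33 °C; then 11 in THF, −33 °C; solid NH4Cl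
Reagents that add atoms: none
Why: NaNH2 eliminates MeOH and HCl from the chloroacetal to give sodium methoxyacetylide (the standard generation of methoxyacetylene), which opens the terminal epoxide by SN2 attack at the unhindered CH2 under basic, Lewis-acid-free conditions, so the C–O stereocentre is untouched and (S)-11 gives (R)-14 (the descriptor changes only through the priority rules).

Step 8
Reactants: 14 (R)-6-methoxy-2-methylhex-1-en-5-yn-3-ol
Product: 15 (R)-tert-butyl[(6-methoxy-2-methylhex-1-en-5-yn-3-yl)oxy]dimethylsilane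
Conditions: TBSCl (1.3 equiv), imidazole (2.6 equiv), DMF, 0 °C to rt; chromatography on Et3N-treated silica
Reagents that add atoms: tert-butyldimethylsilyl chloride CC(C)(C)[Si](C)(C)Cl
Why: Imidazole-buffered silylation of the secondary alcohol, which leaves the acid-sensitive ynol ether intact and removes the hydroxyl group that could otherwise add to the ynol ether or trap the ketene in step 9.

Step 9
Reactants: 8 methyl 5-(diazoacetyl)-2-[4-(tert-butyldimethylsilyloxy)-2-methoxyphenyl]furan-3-carboxylate; 15 (R)-tert-butyl[(6-methoxy-2-methylhex-1-en-5-yn-3-yl)oxy]dimethylsilane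
Product: 20 methyl 2-[4-(tert-butyldimethylsilyloxy)-2-methoxyphenyl]-5-[(2R)-2-(tert-butyldimethylsilyloxy)-3-methylbut-3-en-1-yl]-4-hydroxy-6-methoxy-1-benzofuran-3-carboxylate, via furylketene 16 (not isolated), via cyclobutenone 17 (not isolated), via dienylketene 18 (not isolated), via cyclohexadienone 19 (not isolated)
Conditions: 8 (1.0 equiv), 15 (1.3 equiv), degassed ClCH2CH2Cl, hν (medium-pressure Hg lamp, Pyrex filter, λ > 300 nm), rt; then 80 °C
Reagents that add atoms: none
Why: Light triggers the Wolff rearrangement of 8 (loss of N2 and 1,2-shift of the furyl group to the diazo carbon, forming C7–C7a) to give furylketene 16, to which the electron-rich alkyne 15 adds in a [2+2] step that joins its chain-bearing carbon to the ketene carbonyl carbon (C4–C5) and its methoxy-bearing carbon to the ketene CH (C6–C7), giving cyclobutenone 17. On heating, 17 opens reversibly by a four-electron electrocyclic process to dienylketene 18, whose isomer with the furyl group cis to the ketene closes ring A by a thermal six-electron electrocyclisation onto the free furan β-carbon (C3a–C4), and cyclohexadienone 19 tautomerises to phenol 20. The closest known reaction type is the Danheiser benzannulation in its second-generation (α-diazoketone) form, which is established for heteroaryl diazoketones and for alkoxy- and siloxyalkynes. No stereocentre is created in 20 (those of 17 and 19 are transient), and the (R)-carbinol centre of 15 sits two atoms from the alkyne and is not involved. The step needs regioselectivity in the [2+2] addition, which the polarisation of the ynol ether provides (its CH2-bearing carbon is the nucleophilic one and attacks the ketene carbonyl carbon), and chemoselectivity for the alkyne over the isopropenyl group and the product phenol, which the much higher ketenophilicity of the ynol ether and the slight excess of 15 should secure.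

Step 10
Reactants: 20 methyl 2-[4-(tert-butyldimethylsilyloxy)-2-methoxyphenyl]-5-[(2R)-2-(tert-butyldimethylsilyloxy)-3-methylbut-3-en-1-yl]-4-hydroxy-6-methoxy-1-benzofuran-3-carboxylate
Product: 21 2-[4-(tert-butyldimethylsilyloxy)-2-methoxyphenyl]-5-[(2R)-2-(tert-butyldimethylsilyloxy)-3-methylbut-3-en-1-yl]-3-(hydroxymethyl)-6-methoxy-1-benzofuran-4-ol
Conditions: i-Bu2AlH (4.5 equiv), CH2Cl2, −78 to −20 °C; aq. potassium sodium tartrate; used crude
Reagents that add atoms: none
Why: Ester reduction by i-Bu2AlH (one equivalent is consumed by the C4 phenol), which should take the hydrogen-bonded C3 ester to the primary alcohol at low temperature without touching the silyl ethers or the isolated alkene.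

Step 11
Reactants: 21 2-[4-(tert-butyldimethylsilyloxy)-2-methoxyphenyl]-5-[(2R)-2-(tert-butyldimethylsilyloxy)-3-methylbut-3-en-1-yl]-3-(hydroxymethyl)-6-methoxy-1-benzofuran-4-ol
Product: 22 2-[4-(tert-butyldimethylsilyloxy)-2-methoxyphenyl]-5-[(2R)-2-(tert-butyldimethylsilyloxy)-3-methylbut-3-en-1-yl]-4-hydroxy-6-methoxy-1-benzofuran-3-carbaldehyde
Conditions: activated MnO2 (15 equiv), CH2Cl2, rt
Reagents that add atoms: none
Why: MnO2 oxidation of a benzylic-type (benzofuran-3-yl)methanol to the aldehyde, selective because the secondary allylic alcohol is still silylated, and the product is stabilised by the hydrogen bond from the C4 hydroxyl group.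

Step 12
Reactants: 22 2-[4-(tert-butyldimethylsilyloxy)-2-methoxyphenyl]-5-[(2R)-2-(tert-butyldimethylsilyloxy)-3-methylbut-3-en-1-yl]-4-hydroxy-6-methoxy-1-benzofuran-3-carbaldehyde
Product: 23 4-hydroxy-2-(4-hydroxy-2-methoxyphenyl)-5-[(2R)-2-hydroxy-3-methylbut-3-en-1-yl]-6-methoxy-1-benzofuran-3-carbaldehyde (CNP0183251.1)
Conditions: n-Bu4NF (5 equiv), AcOH (2.5 equiv), THF, 0 to 40 °C
Reagents that add atoms: none
Why: Fluoride cleavage of the aryl and the secondary alkyl silyl ether in an acetic-acid-buffered medium, which should leave the non-enolisable aldehyde, the allylic alcohol, the isopropenyl group and the stereocentre unchanged.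

**Compound list**

1 | 4,5-dibromofuran-2-carboxylic acid | OC(=O)c1cc(Br)c(Br)o1 | starting material
2 | 3-methoxy-4-(4,4,5,5-tetramethyl-1,3,2-dioxaborolan-2-yl)phenol | COc1cc(O)ccc1B1OC(C)(C)C(C)(C)O1 | starting material
3 | 4-bromo-5-(4-hydroxy-2-methoxyphenyl)furan-2-carboxylic acid | COc1cc(O)ccc1-c1oc(C(=O)O)cc1Br | intermediate
4 | 5-(4-hydroxy-2-methoxyphenyl)-4-(methoxycarbonyl)furan-2-carboxylic acid | COC(=O)c1cc(C(=O)O)oc1-c1ccc(O)cc1OC | intermediate
5 | tert-butyldimethylsilyl 5-[4-(tert-butyldimethylsilyloxy)-2-methoxyphenyl]-4-(methoxycarbonyl)furan-2-carboxylate (not isolated) | COC(=O)c1cc(C(=O)O[Si](C)(C)C(C)(C)C)oc1-c1ccc(O[Si](C)(C)C(C)(C)C)cc1OC | intermediate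
6 | 5-[4-(tert-butyldimethylsilyloxy)-2-methoxyphenyl]-4-(methoxycarbonyl)furan-2-carboxylic acid | COC(=O)c1cc(C(=O)O)oc1-c1ccc(O[Si](C)(C)C(C)(C)C)cc1OC | intermediate
7 | methyl 5-(chlorocarbonyl)-2-[4-(tert-butyldimethylsilyloxy)-2-methoxyphenyl]furan-3-carboxylate (not isolated) | COC(=O)c1cc(C(Cl)=O)oc1-c1ccc(O[Si](C)(C)C(C)(C)C)cc1OC | intermediate
8 | methyl 5-(diazoacetyl)-2-[4-(tert-butyldimethylsilyloxy)-2-methoxyphenyl]furan-3-carboxylate | COC(=O)c1cc(C(=O)C=[N+]=[N-])oc1-c1ccc(O[Si](C)(C)C(C)(C)C)cc1OC | intermediate
9 | methacrolein | C=C(C)C=O | starting material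
10 | racemic 2-(prop-1-en-2-yl)oxirane | C=C(C)C1CO1 | intermediate
11 | (S)-2-(prop-1-en-2-yl)oxirane | C=C(C)[C@H]1CO1 | intermediate
12 | chloroacetaldehyde dimethyl acetal (2-chloro-1,1-dimethoxyethane) | COC(CCl)OC | starting material
13 | sodium methoxyacetylide (not isolated) | [Na+].[C-]#COC | intermediate
14 | (R)-6-methoxy-2-methylhex-1-en-5-yn-3-ol | C=C(C)[C@H](O)CC#COC | intermediate
15 | (R)-tert-butyl[(6-methoxy-2-methylhex-1-en-5-yn-3-yl)oxy]dimethylsilane | C=C(C)[C@H](O[Si](C)(C)C(C)(C)C)CC#COC | intermediate
16 | methyl 2-[4-(tert-butyldimethylsilyloxy)-2-methoxyphenyl]-5-(2-oxoethenyl)furan-3-carboxylate, the furylketene (not isolated) | COC(=O)c1cc(C=C=O)oc1-c1ccc(O[Si](C)(C)C(C)(C)C)cc1OC | intermediate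
17 | 4-furyl-3-methoxy-2-[(2R)-2-silyloxy-3-methylbut-3-enyl]cyclobut-2-en-1-one, both epimers at C4 of the four-membered ring (not isolated) | C=C(C)[C@H](O[Si](C)(C)C(C)(C)C)CC1=C(OC)C(c2cc(C(=O)OC)c(-c3ccc(O[Si](C)(C)C(C)(C)C)cc3OC)o2)C1=O | intermediate
18 | dienylketene with the furyl group cis to the ketene-bearing carbon (not isolated) | C=C(C)[C@H](O[Si](C)(C)C(C)(C)C)CC(=C=O)/C(OC)=C\c1cc(C(=O)OC)c(-c2ccc(O[Si](C)(C)C(C)(C)C)cc2OC)o1 | intermediate
19 | 3a-H cyclohexadienone tautomer of 20 (not isolated) | C=C(C)[C@H](O[Si](C)(C)C(C)(C)C)CC1=C(OC)C=C2OC(-c3ccc(O[Si](C)(C)C(C)(C)C)cc3OC)=C(C(=O)OC)C2C1=O | intermediate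
20 | methyl 2-[4-(tert-butyldimethylsilyloxy)-2-methoxyphenyl]-5-[(2R)-2-(tert-butyldimethylsilyloxy)-3-methylbut-3-en-1-yl]-4-hydroxy-6-methoxy-1-benzofuran-3-carboxylate | C=C(C)[C@H](O[Si](C)(C)C(C)(C)C)Cc1c(OC)cc2oc(-c3ccc(O[Si](C)(C)C(C)(C)C)cc3OC)c(C(=O)OC)c2c1O | intermediate
21 | 2-[4-(tert-butyldimethylsilyloxy)-2-methoxyphenyl]-5-[(2R)-2-(tert-butyldimethylsilyloxy)-3-methylbut-3-en-1-yl]-3-(hydroxymethyl)-6-methoxy-1-benzofuran-4-ol | C=C(C)[C@H](O[Si](C)(C)C(C)(C)C)Cc1c(OC)cc2oc(-c3ccc(O[Si](C)(C)C(C)(C)C)cc3OC)c(CO)c2c1O | intermediate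
22 | 2-[4-(tert-butyldimethylsilyloxy)-2-methoxyphenyl]-5-[(2R)-2-(tert-butyldimethylsilyloxy)-3-methylbut-3-en-1-yl]-4-hydroxy-6-methoxy-1-benzofuran-3-carbaldehyde | C=C(C)[C@H](O[Si](C)(C)C(C)(C)C)Cc1c(OC)cc2oc(-c3ccc(O[Si](C)(C)C(C)(C)C)cc3OC)c(C=O)c2c1O | intermediate
23 | 4-hydroxy-2-(4-hydroxy-2-methoxyphenyl)-5-[(2R)-2-hydroxy-3-methylbut-3-en-1-yl]-6-methoxy-1-benzofuran-3-carbaldehyde (CNP0183251.1) | C=C(C)[C@H](O)Cc1c(OC)cc2oc(-c3ccc(O)cc3OC)c(C=O)c2c1O | target

**Step count and risks**

Total steps: 12. Longest linear sequence: 8 steps (steps 1–4 then 9–12, or equally steps 5–8 then 9–12).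

Steps most likely to fail:

Step 9 (benzannulation). The arylfuran chromophore of 8 and of the product may absorb most of the light, so the Wolff rearrangement could be slow. The ketene could be lost through dimerisation or through acylation of the newly formed phenol, the ynol ether could degrade under irradiation, and the thermal electrocyclic sequence could stall at the cyclobutenone. The fallback sets out from 8 and comes back at 20, generating the same ketene without light. Silver-catalysed Wolff rearrangement of 8 in aqueous THF (AgO2CPh, Et3N) should give the homologous acid 2-{5-[4-(tert-butyldimethylsilyloxy)-2-methoxyphenyl]-4-(methoxycarbonyl)furan-2-yl}acetic acid F1. Oxalyl chloride with catalytic DMF should convert it into methyl 5-(2-chloro-2-oxoethyl)-2-[4-(tert-butyldimethylsilyloxy)-2-methoxyphenyl]furan-3-carboxylate F2. Slow addition of i-Pr2NEt to F2 and 15 in toluene at room temperature, followed by heating to 80 °C, should form ketene 16 by dehydrochlorination, and the cascade through 17, 18 and 19 should then deliver 20.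

Step 7 (epoxide opening). The acetylide may attack the allylic epoxide carbon or open the vinyl epoxide in a conjugate fashion instead of attacking CH2. Excess amide may isomerise the epoxide, and the sodium acetylide may react sluggishly in ammonia.

Step 10 (ester reduction). The new 3-hydroxymethyl group lies on an electron-rich 2-arylbenzofuran and may ionise in the presence of the Lewis-acidic aluminium species, leading to loss of the benzylic oxygen (over-reduction to a methyl group) or oligomerisation. The hydrogen-bonded ester may also be reduced incompletely. The fallback sets out from 20 and comes back at 22 without passing through the benzylic alcohol. Treatment of 20 with MeNH(OMe)·HCl and i-PrMgCl (THF, −20 to 0 °C) should give the Weinreb amide 2-[4-(tert-butyldimethylsilyloxy)-2-methoxyphenyl]-5-[(2R)-2-(tert-butyldimethylsilyloxy)-3-methylbut-3-en-1-yl]-4-hydroxy-N,6-dimethoxy-N-methyl-1-benzofuran-3-carboxamide F3. Reduction of F3 with i-Bu2AlH at −78 °C should stop at the chelated tetrahedral intermediate and give aldehyde 22 on work-up.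

**Further compounds**

F1 | step 9 | 2-{5-[4-(tert-butyldimethylsilyloxy)-2-methoxyphenyl]-4-(methoxycarbonyl)furan-2-yl}acetic acid | COC(=O)c1cc(CC(=O)O)oc1-c1ccc(O[Si](C)(C)C(C)(C)C)cc1OC
F2 | step 9 | methyl 5-(2-chloro-2-oxoethyl)-2-[4-(tert-butyldimethylsilyloxy)-2-methoxyphenyl]furan-3-carboxylate | COC(=O)c1cc(CC(Cl)=O)oc1-c1ccc(O[Si](C)(C)C(C)(C)C)cc1OC
F3 | step 10 | 2-[4-(tert-butyldimethylsilyloxy)-2-methoxyphenyl]-5-[(2R)-2-(tert-butyldimethylsilyloxy)-3-methylbut-3-en-1-yl]-4-hydroxy-N,6-dimethoxy-N-methyl-1-benzofuran-3-carboxamide | C=C(C)[C@H](O[Si](C)(C)C(C)(C)C)Cc1c(OC)cc2oc(-c3ccc(O[Si](C)(C)C(C)(C)C)cc3OC)c(C(=O)N(C)OC)c2c1O
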